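**Plan**
- Retrosynthesis: ring C is opened at O1–C2 (cyclodehydration) and at C2–C3 (Baker–Venkataraman acyl transfer). This gives 4-methoxybenzoyl chloride (ring B) and a 2-hydroxy-ω-methoxyacetophenone, whose C6 methyl ether is cut back to a hydroquinone.
- Ring A is then cut at C5–C6 (6π electrocyclisation of a dienylketene) and at C4a–C8a (vinyllithium addition to dimethyl squarate). This works because ring A carries four adjacent oxygenated carbons, C6, C7, C8 and C8a, set between C5–H and the acyl-bearing C4a. The squarate brings C6 to C8a with all four oxygens; the alkenyl unit brings C5 and C4a with the masked methoxyacetyl chain.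
- Forward: methoxyacetyl chloride → vinyl ketone → 1-bromovinyl ketal → squarate adduct; thermolysis builds ring A; ketal hydrolysis, C6 methylation, anisoylation and acyl transfer follow; ring C closes last.
- Stereochemistry: the target is achiral and every racemic centre met on the way is destroyed. The only stereochemical demand is the torquoselectivity of the cyclobutenone opening (hydroxyl outward, alkenyl inward).

Key step: step 7

Remark: compounds 5, 7, 11 and 19 are racemates and are written without stereodescriptors; flavone numbering (C2 to C8a) is used for ring atoms throughout.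

**Step 1**
Reactants: 1 methoxyacetyl chloride
Product: 2 N,2-dimethoxy-N-methylacetamide
Conditions: MeNHOMe·HCl, Et3N (2.2 equiv), CH2Cl2, 0 °C → rt
Reagents that add atoms: N,O-dimethylhydroxylamine hydrochloride, CNOC.Cl
Why: Nucleophilic acyl substitution of the acid chloride by the liberated amine (Weinreb amide formation) is fast and clean and provides the acyl donor that stops at the ketone stage in step 2.

**Step 2**
Reactants: 2 N,2-dimethoxy-N-methylacetamide; 3 vinylmagnesium bromide
Product: 4 1-methoxybut-3-en-2-one
Conditions: CH2=CHMgBr (1.2 equiv), THF, −20 → 0 °C; inverse quench into cold 2 M HCl; dried CH2Cl2 extract carried on as a solution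
Reagents that add atoms: none
Why: In the Weinreb ketone synthesis the magnesium-chelated tetrahedral adduct survives until the quench, so only one vinyl group is delivered, and pouring the mixture into excess cold acid keeps the released N,O-dimethylhydroxylamine protonated so that it cannot add to the new enone.

**Step 3**
Reactants: 4 1-methoxybut-3-en-2-one
Product: 5 3,4-dibromo-1-methoxybutan-2-one (racemic)
Conditions: Br2 (1.0 equiv), CH2Cl2, −78 → −20 °C
Reagents that add atoms: bromine, BrBr
Why: Electrophilic anti addition of bromine across the unhindered vinyl group converts the volatile, polymerisable enone into a stable dibromo ketone whose new CHBr centre is racemic and is removed again in step 5.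

**Step 4**
Reactants: 5 3,4-dibromo-1-methoxybutan-2-one; 6 ethylene glycol
Product: 7 2-(1,2-dibromoethyl)-2-(methoxymethyl)-1,3-dioxolane (racemic)
Conditions: HOCH2CH2OH (3 equiv), p-toluenesulfonic acid monohydrate (cat.), benzene, reflux, Dean–Stark trap
Reagents that add atoms: none
Why: Acid-catalysed ketalisation with azeotropic removal of water is standard for α-halo ketones, and masking the carbonyl before the elimination avoids the sensitive α-bromo vinyl ketone and protects the future C4 carbonyl from the organolithium of step 6.

**Step 5**
Reactants: 7 2-(1,2-dibromoethyl)-2-(methoxymethyl)-1,3-dioxolane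
Product: 8 2-(1-bromoethenyl)-2-(methoxymethyl)-1,3-dioxolane
Conditions: KOt-Bu (1.1 equiv), THF, −20 → 0 °C
Reagents that add atoms: none
Why: In this E2 dehydrobromination the hydrogen on the bromine-bearing carbon next to the two ketal oxygens is the most acidic and can lie anti to the primary bromide, so the 1-bromovinyl ketal should form, as in the known preparation of 2-bromoacrolein acetals from 2,3-dibromopropanal acetals.

**Step 6**
Reactants: 8 2-(1-bromoethenyl)-2-(methoxymethyl)-1,3-dioxolane; 9 dimethyl squarate
Product: 11 4-hydroxy-2,3-dimethoxy-4-{1-[2-(methoxymethyl)-1,3-dioxolan-2-yl]ethenyl}cyclobut-2-en-1-one (racemic), via vinyllithium 10 (not isolated)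
Conditions: t-BuLi (2.0 equiv), THF, −78 °C; cannulate into 9, THF, −78 °C; aq NH4Cl at −78 °C
Reagents that add atoms: none
Why: Bromine–lithium exchange gives the ketal-stabilised vinyllithium (a masked α-acylvinyl anion), and such organolithiums add 1,2 to one carbonyl of dimethyl squarate at −78 °C to give 4-hydroxycyclobutenones when the alkoxide is quenched cold; the carbinol centre forms as a racemate and disappears in step 7.

**Step 7**
Reactants: 11 4-hydroxy-2,3-dimethoxy-4-{1-[2-(methoxymethyl)-1,3-dioxolan-2-yl]ethenyl}cyclobut-2-en-1-one
Product: 14 2,3-dimethoxy-5-[2-(methoxymethyl)-1,3-dioxolan-2-yl]benzene-1,4-diol, via dienylketene 12 (not isolated), via cyclohexadienone 13 (not isolated)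
Conditions: degassed toluene (0.02 M), 110 °C, Ar; aq Na2S2O4 wash
Reagents that add atoms: none
Why: On heating, the cyclobutenone undergoes conrotatory 4π opening of the C1–C4 bond, and because the C4 hydroxyl (a donor) rotates outward, the alkenyl group turns inward and ends cis to the ketene in the (Z)-dienylketene 12. Ring A then closes by a thermal disrotatory 6π electrocyclisation in which the ketene carbon bonds to the terminal CH2 (the C5–C6 bond of the flavone), and enolisation of cyclohexadienone 13 gives the aromatic hydroquinone 14. The closest known reaction type is the Moore rearrangement of 4-alkenyl-4-hydroxycyclobutenones made from squarate esters, which gives hydroquinones and, after oxidation, quinones. No stereocentre is created: the racemic carbinol carbon of 11 becomes the sp2 carbon C8a. The step needs inward rotation of the alkenyl group and clean closure, which the torquoselectivity of the hydroxyl, the unhindered CH2 terminus and the non-conjugating ketal (the vinyl group can act only as the 2π partner) should secure, and it needs the product to stay at the hydroquinone level, which degassed solvent, argon and the Na2S2O4 wash should secure.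

**Step 8**
Reactants: 14 2,3-dimethoxy-5-[2-(methoxymethyl)-1,3-dioxolan-2-yl]benzene-1,4-diol
Product: 15 1-(2,5-dihydroxy-3,4-dimethoxyphenyl)-2-methoxyethan-1-one
Conditions: 2 M HCl, THF (degassed), 40 °C, Ar
Reagents that add atoms: water, O
Why: Acid-catalysed hydrolysis of the dioxolane proceeds through a benzylic oxocarbenium ion stabilised by the electron-rich ring, while the hydroquinone is stable to non-oxidising acid under argon.

**Step 9**
Reactants: 15 1-(2,5-dihydroxy-3,4-dimethoxyphenyl)-2-methoxyethan-1-one
Product: 16 1-(2-hydroxy-3,4,5-trimethoxyphenyl)-2-methoxyethan-1-one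
Conditions: Me2SO4 (1.05 equiv), K2CO3 (1.1 equiv), acetone (degassed), reflux, Ar
Reagents that add atoms: dimethyl sulfate, COS(=O)(=O)OC
Why: Williamson O-methylation with one equivalent of dimethyl sulfate should take place at the hydroxyl meta to the acyl group (the future C6 oxygen) because the ortho hydroxyl is locked in a hydrogen bond to the ketone and is far less nucleophilic, the selectivity long used for 2,5-dihydroxyacetophenones.

**Step 10**
Reactants: 16 1-(2-hydroxy-3,4,5-trimethoxyphenyl)-2-methoxyethan-1-one; 17 4-methoxybenzoyl chloride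
Product: 18 2,3,4-trimethoxy-6-(2-methoxyacetyl)phenyl 4-methoxybenzoate
Conditions: pyridine, 4-(dimethylamino)pyridine (cat.), 0 → 50 °C
Reagents that add atoms: none
Why: Acylation of the phenol by the acid chloride under nucleophilic catalysis in pyridine overcomes the hydrogen bond and the flanking substituents and installs the anisoyl group for the acyl transfer.

**Step 11**
Reactants: 18 2,3,4-trimethoxy-6-(2-methoxyacetyl)phenyl 4-methoxybenzoate
Product: 19 1-(2-hydroxy-3,4,5-trimethoxyphenyl)-2-methoxy-3-(4-methoxyphenyl)propane-1,3-dione (racemic)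
Conditions: KOt-Bu (2.2 equiv), THF, 0 °C → rt; then 1 M HCl
Reagents that add atoms: none
Why: In the Baker–Venkataraman rearrangement the potassium enolate at the methoxy-bearing α-carbon attacks the neighbouring aryl ester in an intramolecular Claisen condensation and expels the phenoxide, forming the C2–C3 bond, and the new central stereocentre is racemic, enolisable and lost in step 12.

**Step 12**
Reactants: 19 1-(2-hydroxy-3,4,5-trimethoxyphenyl)-2-methoxy-3-(4-methoxyphenyl)propane-1,3-dione
Product: 20 auranetin, 3,6,7,8-tetramethoxy-2-(4-methoxyphenyl)-4H-chromen-4-one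
Conditions: H2SO4 (cat.), AcOH, 90 °C
Reagents that add atoms: none
Why: In this acid-catalysed cyclodehydration the phenol adds to the anisoyl carbonyl (6-exo-trig) and the hemiketal loses water across C2–C3 to give the aromatic pyranone ring C, the methyl ethers being stable to brief warming in acetic acid.

**Compound list**
1 | methoxyacetyl chloride | COCC(=O)Cl | starting material
2 | N,2-dimethoxy-N-methylacetamide | COCC(=O)N(C)OC | intermediate
3 | vinylmagnesium bromide | C=C[Mg]Br | starting material
4 | 1-methoxybut-3-en-2-one | COCC(=O)C=C | intermediate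
5 | 3,4-dibromo-1-methoxybutan-2-one (racemic) | COCC(=O)C(Br)CBr | intermediate
6 | ethylene glycol | OCCO | starting material
7 | 2-(1,2-dibromoethyl)-2-(methoxymethyl)-1,3-dioxolane (racemic) | COCC1(OCCO1)C(Br)CBr | intermediate
8 | 2-(1-bromoethenyl)-2-(methoxymethyl)-1,3-dioxolane | COCC1(OCCO1)C(Br)=C | intermediate
9 | dimethyl squarate (3,4-dimethoxycyclobut-3-ene-1,2-dione) | COC1=C(OC)C(=O)C1=O | starting material
10 | {1-[2-(methoxymethyl)-1,3-dioxolan-2-yl]ethenyl}lithium (vinyllithium; formed and used in the flask) | [Li]C(=C)C1(COC)OCCO1 | intermediate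
11 | 4-hydroxy-2,3-dimethoxy-4-{1-[2-(methoxymethyl)-1,3-dioxolan-2-yl]ethenyl}cyclobut-2-en-1-one (racemic) | COCC1(OCCO1)C(=C)C1(O)C(OC)=C(OC)C1=O | intermediate
12 | (3Z)-4-hydroxy-2,3-dimethoxy-5-[2-(methoxymethyl)-1,3-dioxolan-2-yl]hexa-1,3,5-trien-1-one (dienylketene; formed and used in the flask) | O=C=C(OC)/C(OC)=C(/O)C(=C)C1(COC)OCCO1 | intermediate
13 | 4-hydroxy-2,3-dimethoxy-5-[2-(methoxymethyl)-1,3-dioxolan-2-yl]cyclohexa-2,4-dien-1-one (cyclohexadienone; formed and used in the flask) | COCC1(OCCO1)C1=C(O)C(OC)=C(OC)C(=O)C1 | intermediate
14 | 2,3-dimethoxy-5-[2-(methoxymethyl)-1,3-dioxolan-2-yl]benzene-1,4-diol | COCC1(OCCO1)c1cc(O)c(OC)c(OC)c1O | intermediate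
15 | 1-(2,5-dihydroxy-3,4-dimethoxyphenyl)-2-methoxyethan-1-one | COCC(=O)c1cc(O)c(OC)c(OC)c1O | intermediate
16 | 1-(2-hydroxy-3,4,5-trimethoxyphenyl)-2-methoxyethan-1-one | COCC(=O)c1cc(OC)c(OC)c(OC)c1O | intermediate
17 | 4-methoxybenzoyl chloride | COc1ccc(cc1)C(=O)Cl | starting material
18 | 2,3,4-trimethoxy-6-(2-methoxyacetyl)phenyl 4-methoxybenzoate | COCC(=O)c1cc(OC)c(OC)c(OC)c1OC(=O)c1ccc(OC)cc1 | intermediate
19 | 1-(2-hydroxy-3,4,5-trimethoxyphenyl)-2-methoxy-3-(4-methoxyphenyl)propane-1,3-dione (racemic) | COc1ccc(cc1)C(=O)C(OC)C(=O)c1cc(OC)c(OC)c(OC)c1O | intermediate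
20 | auranetin, 3,6,7,8-tetramethoxy-2-(4-methoxyphenyl)-4H-chromen-4-one | COc1ccc(-c2oc3c(OC)c(OC)c(OC)cc3c(=O)c2OC)cc1 | target

Total step count: 12
Longest linear sequence: 12 steps (1 to 20); 3, 6, 9 and 17 are purchased and enter directly.

**Steps most likely to fail**

Step 7 (key step). The electron-rich hydroquinone may oxidise in air during work-up and chromatography, or degrade on prolonged heating, so that material is spread over two oxidation levels. The fallback sets out from 11. The thermolysis is run as before and the crude mixture is then oxidised on purpose (Ag2O, Et2O, rt) to 2,3-dimethoxy-5-[2-(methoxymethyl)-1,3-dioxolan-2-yl]cyclohexa-2,5-diene-1,4-dione F1, which should be stable to air and silica. Reduction with aqueous Na2S2O4 in EtOAc just before the hydrolysis brings the route back at 14.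

Step 9. Methylation may occur at both hydroxyls, or at the wrong one, if the hydrogen bond does not differentiate them enough, and the hydroquinone may autoxidise under base. The fallback sets out from 11 and fixes the regiochemistry before the ring is made:
- The tertiary hydroxyl is silylated (t-BuMe2SiOTf, 2,6-lutidine, CH2Cl2, −78 °C) to 4-[(tert-butyldimethylsilyl)oxy]-2,3-dimethoxy-4-{1-[2-(methoxymethyl)-1,3-dioxolan-2-yl]ethenyl}cyclobut-2-en-1-one F2.
- The same ring opening and 6π closure (toluene, 110 °C) should give 4-[(tert-butyldimethylsilyl)oxy]-2,3-dimethoxy-5-[2-(methoxymethyl)-1,3-dioxolan-2-yl]phenol F3, in which only the future C6 hydroxyl is free and no free hydroquinone is handled.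
- Methylation (MeI, K2CO3, acetone) gives tert-butyldimethyl{2,3,4-trimethoxy-6-[2-(methoxymethyl)-1,3-dioxolan-2-yl]phenoxy}silane F4.
- Bu4NF in THF followed by 2 M HCl removes the silyl ether and the ketal and returns the route at 16, bypassing steps 8 and 9.

Step 5. Elimination may run towards the wrong carbon (loss of the secondary bromide), or a second dehydrobromination may lead on to the alkyne. The fallback sets out from 5. The ketone itself is dehydrobrominated with Et3N (CH2Cl2, 0 °C), an E1cB elimination whose direction is fixed by the acidity of the α-hydrogen, to give 3-bromo-1-methoxybut-3-en-2-one F5. This is ketalised without heat by silyl transfer (1,2-bis(trimethylsilyloxy)ethane, trimethylsilyl trifluoromethanesulfonate cat., CH2Cl2, −78 °C), which returns the route at 8 and bypasses 7.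

**Further compounds**
F1 | step 7 | 2,3-dimethoxy-5-[2-(methoxymethyl)-1,3-dioxolan-2-yl]cyclohexa-2,5-diene-1,4-dione | COCC1(OCCO1)C1=CC(=O)C(OC)=C(OC)C1=O
F2 | step 9 | 4-[(tert-butyldimethylsilyl)oxy]-2,3-dimethoxy-4-{1-[2-(methoxymethyl)-1,3-dioxolan-2-yl]ethenyl}cyclobut-2-en-1-one (racemic) | COCC1(OCCO1)C(=C)C1(O[Si](C)(C)C(C)(C)C)C(OC)=C(OC)C1=O
F3 | step 9 | 4-[(tert-butyldimethylsilyl)oxy]-2,3-dimethoxy-5-[2-(methoxymethyl)-1,3-dioxolan-2-yl]phenol | COCC1(OCCO1)c1cc(O)c(OC)c(OC)c1O[Si](C)(C)C(C)(C)C
F4 | step 9 | tert-butyldimethyl{2,3,4-trimethoxy-6-[2-(methoxymethyl)-1,3-dioxolan-2-yl]phenoxy}silane | COCC1(OCCO1)c1cc(OC)c(OC)c(OC)c1O[Si](C)(C)C(C)(C)C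
F5 | step 5 | 3-bromo-1-methoxybut-3-en-2-one | COCC(=O)C(Br)=C
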